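The seven-membered ring, written as its C6 enol, is a cyclohepta-1,4-diene (C5=C6(O)–C7H2–C8=C9; daucane numbering, C1 is the methyl-bearing ring-fusion carbon and C10 its ring CH2 neighbour). This is the retron of a cis-divinylcyclopropane (Cope) rearrangement, and the route rests on making C1–C10 that way. The precursor is a siloxycyclopropane (C6–C7–C8) carrying the cyclopentenyl arm C5=C1 on C6 and a vinyl arm C9=C10 on C8. One thermal operation opens the three-membered ring, closes the hydroazulene, sets quaternary C1 by chirality transfer and delivers C6 as a silyl enol ether. The cyclopropane comes from asymmetric rhodium-carbenoid cyclopropanation of a 2-siloxydiene.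

Key step: step 10

Remark on descriptors: all intermediates carry the atom numbers of the target (C14 = methyl on C8, C15 = methyl on C1); β is the face of the five-membered ring that holds the C4 hydroxyl (and the C1 methyl in the target), α the opposite face.
Remark on the catalyst: Rh2(S-DOSP)4 is written by analogy with the known sense of styrene cyclopropanation with this catalyst family; should the sense on this substrate be the opposite, Rh2(R-DOSP)4 is used instead.
Remark on isolation: cyclopropane 13 is assumed to survive work-up at or below 25 °C, because the cis methyl on the cyclopentenyl terminus raises the Cope barrier; any portion that has already rearranged is carried into step 10.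

Step 1
Reactants: 1 (4R)-4-[(tert-butyldimethylsilyl)oxy]cyclopent-2-en-1-one
Product: 2 (3R,4R)-4-[(tert-butyldimethylsilyl)oxy]-3-methyl-1-[(trimethylsilyl)oxy]cyclopent-1-ene (methyl trans to OTBS)
Conditions: Me2CuLi, TMSCl, THF/Et2O, −78 °C
Reagents that add atoms: lithium dimethylcuprate ([Li+].C[Cu-]C); chlorotrimethylsilane (C[Si](C)(C)Cl)
Why: Conjugate addition of the Gilman cuprate anti to the silyloxy group with in situ O-silylation fixes the enolate toward C5; the C1 stereocenter formed here is removed again in step 2.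

Step 2
Reactants: 2 (3R,4R)-4-[(tert-butyldimethylsilyl)oxy]-3-methyl-1-[(trimethylsilyl)oxy]cyclopent-1-ene
Product: 3 (4R)-4-[(tert-butyldimethylsilyl)oxy]-3-methylcyclopent-2-en-1-one
Conditions: Pd(OAc)2 (1.1 equiv), MeCN, rt
Reagents that add atoms: none
Why: Saegusa–Ito oxidation: the palladium enolate at C5 loses the C1 hydrogen by β-hydride elimination and restores the enone with the methyl on C1, leaving C2 untouched.

Step 3
Reactants: 3 (4R)-4-[(tert-butyldimethylsilyl)oxy]-3-methylcyclopent-2-en-1-one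
Product: 4 (4R)-4-[(tert-butyldimethylsilyl)oxy]-2-iodo-3-methylcyclopent-2-en-1-one
Conditions: I2, pyridine, CH2Cl2, 0 °C to rt
Reagents that add atoms: iodine (II)
Why: α-Iodination of an enone by the pyridine addition–iodination–elimination pathway places iodine on C5 only and creates no stereocenter.

Step 4
Reactants: 4 (4R)-4-[(tert-butyldimethylsilyl)oxy]-2-iodo-3-methylcyclopent-2-en-1-one
Product: 5 (1R,4R)-4-[(tert-butyldimethylsilyl)oxy]-2-iodo-3-methyl-1-(propan-2-yl)cyclopent-2-en-1-ol (OH cis to OTBS)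
Conditions: iPrMgCl, anhydrous CeCl3, THF, −78 °C
Reagents that add atoms: isopropylmagnesium chloride (CC(C)[Mg]Cl)
Why: 1,2-Addition of the organocerium reagent to the enone carbonyl should occur anti to the C2 silyloxy group, so that the C4 hydroxyl is β (cis to OTBS) and the isopropyl group α.

Step 5
Reactants: 5 (1R,4R)-4-[(tert-butyldimethylsilyl)oxy]-2-iodo-3-methyl-1-(propan-2-yl)cyclopent-2-en-1-ol
Product: 8 1-[(3R,5R)-3,5-dihydroxy-2-methyl-5-(propan-2-yl)cyclopent-1-en-1-yl]ethan-1-one (cis diol), via ethyl enol ether 6 (not isolated), via silyl ether ketone 7 (not isolated)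
Conditions: tributyl(1-ethoxyvinyl)stannane, Pd(PPh3)4 (5 mol%), CuI (10 mol%), toluene, 90 °C; then 2 M aq. HCl, THF, rt
Reagents that add atoms: tributyl(1-ethoxyvinyl)stannane (CCCC[Sn](CCCC)(CCCC)C(=C)OCC); water (O)
Why: Stille coupling of the alkenyl iodide with the α-alkoxyvinylstannane, then acid hydrolysis of the enol ether to the methyl ketone and of the secondary silyl ether; no stereocenter is touched.

Step 6
Reactants: 8 1-[(3R,5R)-3,5-dihydroxy-2-methyl-5-(propan-2-yl)cyclopent-1-en-1-yl]ethan-1-one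
Product: 9 (1S,4R)-3-acetyl-4-hydroxy-2-methyl-4-(propan-2-yl)cyclopent-2-en-1-yl benzoate (benzoate α, trans to the C4 hydroxyl)
Conditions: PhCO2H, PPh3, DIAD, THF, 0 °C to rt
Reagents that add atoms: benzoic acid (O=C(O)c1ccccc1)
Why: Mitsunobu reaction: SN2 displacement of the activated secondary allylic C2 hydroxyl by benzoate inverts C2 from β to α, the tertiary C4 hydroxyl being inert.

Step 7
Reactants: 9 (1S,4R)-3-acetyl-4-hydroxy-2-methyl-4-(propan-2-yl)cyclopent-2-en-1-yl benzoate
Product: 10 (1S,4R)-2-methyl-4-(propan-2-yl)-4-[(triethylsilyl)oxy]-3-{1-[(triethylsilyl)oxy]ethenyl}cyclopent-2-en-1-yl benzoate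
Conditions: TESOTf (2.5 equiv), Et3N, CH2Cl2, −78 to 0 °C
Reagents that add atoms: triethylsilyl trifluoromethanesulfonate (CC[Si](CC)(CC)OS(=O)(=O)C(F)(F)F)
Why: Soft enolisation and O-silylation of the methyl ketone gives the kinetic 2-siloxydiene (C6=C7) while the tertiary alcohol is silylated in the same flask.

Step 8
Reactants: 11 methyl but-3-enoate
Product: 12 methyl 2-diazobut-3-enoate
Conditions: 4-acetamidobenzenesulfonyl azide, DBU, MeCN, 0 °C; used at once as a cold pentane solution
Reagents that add atoms: 4-acetamidobenzenesulfonyl azide (CC(=O)Nc1ccc(cc1)S(=O)(=O)N=[N+]=[N-])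
Why: Regitz diazo transfer to the doubly activated (allylic and α-ester) methylene gives the vinyldiazoacetate.

Step 9
Reactants: 10 (1S,4R)-2-methyl-4-(propan-2-yl)-4-[(triethylsilyl)oxy]-3-{1-[(triethylsilyl)oxy]ethenyl}cyclopent-2-en-1-yl benzoate; 12 methyl 2-diazobut-3-enoate
Product: 13 methyl (1S,2R)-2-[(3S,5R)-3-(benzoyloxy)-2-methyl-5-(propan-2-yl)-5-(triethylsilyloxy)cyclopent-1-en-1-yl]-1-ethenyl-2-[(triethylsilyl)oxy]cyclopropane-1-carboxylate (cyclopentenyl and ethenyl cis)
Conditions: Rh2(S-DOSP)4 (1 mol%), pentane, −78 °C, slow addition of 12, then 0 °C; Et3N-deactivated silica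
Reagents that add atoms: none
Why: Rhodium(II) donor/acceptor vinylcarbenoid cyclopropanation of the terminal enol ether double bond C6=C7: the alkenyl substituent on C6 is expected cis to the carbenoid's vinyl group, as in tandem cyclopropanation/Cope reactions of 2-substituted dienes, and the chiral prolinate catalyst sets the absolute configuration of C6 and C8.

Step 10
Reactants: 13 methyl (1S,2R)-2-[(3S,5R)-3-(benzoyloxy)-2-methyl-5-(propan-2-yl)-5-(triethylsilyloxy)cyclopent-1-en-1-yl]-1-ethenyl-2-[(triethylsilyl)oxy]cyclopropane-1-carboxylate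
Product: 14 methyl 2α-(benzoyloxy)-4β,6-bis(triethylsilyloxy)dauca-5,8-dien-14-oate (C1 methyl β; C6 triethylsilyl enol ether)
Conditions: toluene (0.02 M), BHT (cat.), base-washed glass, 100 °C
Reagents that add atoms: none
Why: Thermal [3,3]-sigmatropic divinylcyclopropane–cycloheptadiene (Cope) rearrangement: the C5=C1 and C9=C10 arms, held cis on the cyclopropane, fold endo over the three-membered ring and C10 bonds to C1 while the strained, donor/acceptor-weakened C6–C8 bond breaks. The closest known reaction type is the tandem cyclopropanation/Cope route from vinylcarbenoids and dienes to cycloheptadienes, including 2-methylcycloalkenyl dienes that give methyl-bearing quaternary carbons. The seven-membered ring closes by ring expansion (3 to 7) through a six-centre boat transition state, the only one that gives two cis ring alkenes (C5=C6 and C8=C9). The new quaternary stereocenter C1 is set by chirality transfer from C6/C8: with C8 on the α face of the cyclopentene, the suprafacial shift puts C10 on the α face of C1 and leaves the methyl β, while C6 and C8 become sp2. The step needs the concerted shift to outrun heterolytic opening of the push–pull cyclopropane, which would erase the stereochemical information; this is secured by the cis arrangement from step 9, the non-polar acid-free medium and the absence of a cis alkyl C–H for a 1,5-hydrogen shift, the cis methyl on C1 only raising the temperature needed.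

Step 11
Reactants: 14 methyl 2α-(benzoyloxy)-4β,6-bis(triethylsilyloxy)dauca-5,8-dien-14-oate
Product: 15 4β,6-bis(triethylsilyloxy)dauca-5,8-diene-2α,14-diol
Conditions: DIBAL-H (6 equiv), CH2Cl2, −78 °C; Rochelle salt work-up
Reagents that add atoms: none
Why: DIBAL reduction takes the conjugated ester to the primary allylic alcohol and cleaves the benzoate in the same operation, the silyl enol ether keeping C6 masked.

Step 12
Reactants: 15 4β,6-bis(triethylsilyloxy)dauca-5,8-diene-2α,14-diol
Product: 17 4β,6-bis(triethylsilyloxy)dauca-5,8-dien-2α-ol, via allylic mesylate 16 (not isolated)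
Conditions: MsCl (1.05 equiv), Et3N, THF, −40 °C; then LiBHEt3, −40 to 0 °C
Reagents that add atoms: none
Why: Selective sulfonylation of the primary allylic alcohol over the neopentyl-type secondary C2 alcohol, then SN2 hydride displacement, turns C14 into the methyl group.

Step 13
Reactants: 17 4β,6-bis(triethylsilyloxy)dauca-5,8-dien-2α-ol
Product: 18 4β,6-bis(triethylsilyloxy)dauca-5,8-dien-2α-yl acetate
Conditions: Ac2O, DMAP (cat.), pyridine, CH2Cl2, rt
Reagents that add atoms: acetic anhydride (CC(=O)OC(C)=O)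
Why: DMAP-catalysed acetylation of the only free hydroxyl installs the C2 acetate with retention.

Step 14
Reactants: 18 4β,6-bis(triethylsilyloxy)dauca-5,8-dien-2α-yl acetate
Product: 19 2α-acetoxy-4β-hydroxy-5αH-dauc-8-en-6-one (trans ring fusion)
Conditions: HF·pyridine, pyridine, THF, 0 °C to rt; if needed brief Et3N, CH2Cl2
Reagents that add atoms: none
Why: Desilylation frees the C6 ketone and the C4 hydroxyl; C5 should settle as the trans-fused epimer (H α), in which C6 sits cis to the hydroxyl and not to the isopropyl group and can accept an O4–H hydrogen bond.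

Step 15
Reactants: 19 2α-acetoxy-4β-hydroxy-5αH-dauc-8-en-6-one
Product: 20 2α-acetoxy-5αH-dauc-8-ene-4β,6α-diol
Conditions: Me4NBH(OAc)3, MeCN/AcOH (1:1), −25 °C
Reagents that add atoms: none
Why: Evans–Saksena hydroxyl-directed reduction: the C4 alkoxyborohydride delivers hydride through a chair six-membered transition state to the inner (β) face of C6, which should give the 6α-alcohol (anti-1,3-diol).

Step 16
Reactants: 20 2α-acetoxy-5αH-dauc-8-ene-4β,6α-diol
Product: 21 2α-acetoxy-4β-hydroxy-5αH-dauc-8-en-6α-yl 4-methoxybenzoate (target, CNP0171090.1)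
Conditions: 4-methoxybenzoyl chloride, Et3N, DMAP, CH2Cl2, 0 °C to rt
Reagents that add atoms: 4-methoxybenzoyl chloride (COc1ccc(cc1)C(Cl)=O)
Why: Acylation of the secondary C6 hydroxyl in the presence of the unreactive tertiary C4 hydroxyl completes the target with retention at C6.

Compound list
1 | (4R)-4-[(tert-butyldimethylsilyl)oxy]cyclopent-2-en-1-one | O=C1C=C[C@H](O[Si](C)(C)C(C)(C)C)C1 | starting material
2 | (3R,4R)-4-[(tert-butyldimethylsilyl)oxy]-3-methyl-1-[(trimethylsilyl)oxy]cyclopent-1-ene | C[Si](C)(C)OC1=C[C@@H](C)[C@H](O[Si](C)(C)C(C)(C)C)C1 | intermediate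
3 | (4R)-4-[(tert-butyldimethylsilyl)oxy]-3-methylcyclopent-2-en-1-one | O=C1C=C(C)[C@H](O[Si](C)(C)C(C)(C)C)C1 | intermediate
4 | (4R)-4-[(tert-butyldimethylsilyl)oxy]-2-iodo-3-methylcyclopent-2-en-1-one | O=C1C(I)=C(C)[C@H](O[Si](C)(C)C(C)(C)C)C1 | intermediate
5 | (1R,4R)-4-[(tert-butyldimethylsilyl)oxy]-2-iodo-3-methyl-1-(propan-2-yl)cyclopent-2-en-1-ol | CC(C)[C@]1(O)C[C@@H](O[Si](C)(C)C(C)(C)C)C(C)=C1I | intermediate
6 | (1R,4R)-4-[(tert-butyldimethylsilyl)oxy]-2-(1-ethoxyethenyl)-3-methyl-1-(propan-2-yl)cyclopent-2-en-1-ol | CC(C)[C@]1(O)C[C@@H](O[Si](C)(C)C(C)(C)C)C(C)=C1C(=C)OCC | intermediate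
7 | 1-[(3R,5R)-3-[(tert-butyldimethylsilyl)oxy]-5-hydroxy-2-methyl-5-(propan-2-yl)cyclopent-1-en-1-yl]ethan-1-one | CC(C)[C@]1(O)C[C@@H](O[Si](C)(C)C(C)(C)C)C(C)=C1C(C)=O | intermediate
8 | 1-[(3R,5R)-3,5-dihydroxy-2-methyl-5-(propan-2-yl)cyclopent-1-en-1-yl]ethan-1-one | CC(C)[C@]1(O)C[C@@H](O)C(C)=C1C(C)=O | intermediate
9 | (1S,4R)-3-acetyl-4-hydroxy-2-methyl-4-(propan-2-yl)cyclopent-2-en-1-yl benzoate | CC(C)[C@]1(O)C[C@H](OC(=O)c2ccccc2)C(C)=C1C(C)=O | intermediate
10 | (1S,4R)-2-methyl-4-(propan-2-yl)-4-[(triethylsilyl)oxy]-3-{1-[(triethylsilyl)oxy]ethenyl}cyclopent-2-en-1-yl benzoate | C=C(O[Si](CC)(CC)CC)C1=C(C)[C@@H](OC(=O)c2ccccc2)C[C@@]1(O[Si](CC)(CC)CC)C(C)C | intermediate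
11 | methyl but-3-enoate | C=CCC(=O)OC | starting material
12 | methyl 2-diazobut-3-enoate | C=CC(=[N+]=[N-])C(=O)OC | intermediate
13 | methyl (1S,2R)-2-[(3S,5R)-3-(benzoyloxy)-2-methyl-5-(propan-2-yl)-5-(triethylsilyloxy)cyclopent-1-en-1-yl]-1-ethenyl-2-[(triethylsilyl)oxy]cyclopropane-1-carboxylate | C=C[C@@]1(C(=O)OC)C[C@@]1(O[Si](CC)(CC)CC)C2=C(C)[C@@H](OC(=O)c3ccccc3)C[C@@]2(O[Si](CC)(CC)CC)C(C)C | intermediate
14 | methyl 2α-(benzoyloxy)-4β,6-bis(triethylsilyloxy)dauca-5,8-dien-14-oate | COC(=O)C1=CC[C@@]2(C)[C@@H](OC(=O)c3ccccc3)C[C@@](O[Si](CC)(CC)CC)(C(C)C)C2=C(O[Si](CC)(CC)CC)C1 | intermediate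
15 | 4β,6-bis(triethylsilyloxy)dauca-5,8-diene-2α,14-diol | OCC1=CC[C@@]2(C)[C@@H](O)C[C@@](O[Si](CC)(CC)CC)(C(C)C)C2=C(O[Si](CC)(CC)CC)C1 | intermediate
16 | 2α-hydroxy-4β,6-bis(triethylsilyloxy)dauca-5,8-dien-14-yl methanesulfonate | CS(=O)(=O)OCC1=CC[C@@]2(C)[C@@H](O)C[C@@](O[Si](CC)(CC)CC)(C(C)C)C2=C(O[Si](CC)(CC)CC)C1 | intermediate
17 | 4β,6-bis(triethylsilyloxy)dauca-5,8-dien-2α-ol | CC1=CC[C@@]2(C)[C@@H](O)C[C@@](O[Si](CC)(CC)CC)(C(C)C)C2=C(O[Si](CC)(CC)CC)C1 | intermediate
18 | 4β,6-bis(triethylsilyloxy)dauca-5,8-dien-2α-yl acetate | CC1=CC[C@@]2(C)[C@@H](OC(C)=O)C[C@@](O[Si](CC)(CC)CC)(C(C)C)C2=C(O[Si](CC)(CC)CC)C1 | intermediate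
19 | 2α-acetoxy-4β-hydroxy-5αH-dauc-8-en-6-one | CC1=CC[C@@]2(C)[C@@H](OC(C)=O)C[C@@](O)(C(C)C)[C@@H]2C(=O)C1 | intermediate
20 | 2α-acetoxy-5αH-dauc-8-ene-4β,6α-diol | CC1=CC[C@@]2(C)[C@@H](OC(C)=O)C[C@@](O)(C(C)C)[C@@H]2[C@@H](O)C1 | intermediate
21 | 2α-acetoxy-4β-hydroxy-5αH-dauc-8-en-6α-yl 4-methoxybenzoate (CNP0171090.1) | COc1ccc(C(=O)O[C@H]2CC(C)=CC[C@@]3(C)[C@@H](OC(C)=O)C[C@@](O)(C(C)C)[C@H]23)cc1 | target

Total step count: 16. Longest linear sequence: 15 steps (steps 1–7 and 9–16); step 8 is a one-step side branch.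

Steps most likely to fail

1. Step 10 (key step). The push–pull cyclopropane may open heterolytically along C6–C8 faster than the congested boat transition state is reached. That would leak the stereochemical information to C1 or give an open-chain keto ester. The fallback sets out from 13 and removes the acceptor before the rearrangement. DIBAL-H at −78 °C should reduce the ester (and cleave the benzoate) to the cyclopropylcarbinol diol F1, a plain 1-siloxy-cis-1,2-dialkenylcyclopropane with no zwitterionic pathway. Heating F1 in toluene should give the same Cope product one oxidation level lower, which is 15, where the route is rejoined.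

2. Step 9. Face selectivity may be poor if catalyst control and the bias of the chiral, congested diene are mismatched; the carbenoid may also react at its vinylogous position. The fallback sets out from 10 and replaces catalyst control by auxiliary control. (S)-Pantolactone is acylated with but-3-enoyl chloride to the ester F2, and diazo transfer gives the diazo ester F3. Cyclopropanation of 10 with F3 under achiral Rh2(OOct)4 in pentane should give the cyclopropane F4, the α-hydroxy-ester auxiliary shielding one face of the carbenoid (the antipodal auxiliary is taken if the sense demands it). Heating F4 gives the Cope product F5, and the DIBAL reduction of step 11 removes auxiliary and benzoate together and returns to 15.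

3. Step 15. Hydride may be delivered intermolecularly from the exposed outer face of C6 instead of intramolecularly from the C4 alkoxyborohydride, which would give the 6β-alcohol. The fallback sets out from 19 and uses that preference deliberately. NaBH4/CeCl3 in MeOH at −78 °C should attack from the outer face and give the 6β-alcohol F6. A Mitsunobu reaction of F6 with 4-methoxybenzoic acid (PPh3, DIAD, toluene) then inverts C6 and installs the ester in one operation, arriving directly at 21.

Further compounds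
F1 | step 10 | [(1R,2S)-1-ethenyl-2-[(3S,5R)-3-hydroxy-2-methyl-5-(propan-2-yl)-5-(triethylsilyloxy)cyclopent-1-en-1-yl]-2-(triethylsilyloxy)cyclopropyl]methanol | OC[C@]1(C=C)C[C@@]1(O[Si](CC)(CC)CC)C2=C(C)[C@@H](O)C[C@@]2(O[Si](CC)(CC)CC)C(C)C
F2 | step 9 | (3S)-4,4-dimethyl-2-oxooxolan-3-yl but-3-enoate | C=CCC(=O)O[C@@H]1C(=O)OCC1(C)C
F3 | step 9 | (3S)-4,4-dimethyl-2-oxooxolan-3-yl 2-diazobut-3-enoate | C=CC(=[N+]=[N-])C(=O)O[C@@H]1C(=O)OCC1(C)C
F4 | step 9 | (3S)-4,4-dimethyl-2-oxooxolan-3-yl (1S,2R)-2-[(3S,5R)-3-(benzoyloxy)-2-methyl-5-(propan-2-yl)-5-(triethylsilyloxy)cyclopent-1-en-1-yl]-1-ethenyl-2-[(triethylsilyl)oxy]cyclopropane-1-carboxylate | C=C[C@@]1(C(=O)O[C@@H]3C(=O)OCC3(C)C)C[C@@]1(O[Si](CC)(CC)CC)C2=C(C)[C@@H](OC(=O)c4ccccc4)C[C@@]2(O[Si](CC)(CC)CC)C(C)C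
F5 | step 9 | (3S)-4,4-dimethyl-2-oxooxolan-3-yl 2α-(benzoyloxy)-4β,6-bis(triethylsilyloxy)dauca-5,8-dien-14-oate | CC1(C)COC(=O)[C@H]1OC(=O)C1=CC[C@@]2(C)[C@@H](OC(=O)c3ccccc3)C[C@@](O[Si](CC)(CC)CC)(C(C)C)C2=C(O[Si](CC)(CC)CC)C1
F6 | step 15 | 2α-acetoxy-5αH-dauc-8-ene-4β,6β-diol | CC1=CC[C@@]2(C)[C@@H](OC(C)=O)C[C@@](O)(C(C)C)[C@@H]2[C@H](O)C1
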